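**Retrosynthetic overview**

- The strategy rests on ring A, the 4-hydroxy-3-methylfuran-2(5H)-one. Its C5 carries an exocyclic C=CH whose CH carbon lies trans to the ring oxygen and is bonded to the CH(CH3) stereocentre and then a CH2. This pattern maps onto a cis-enynoic acid plus crotonaldehyde.
- Late disconnections: the tetronic acid O–H (from its methyl ether), then the σ-bond between the two alkenes of the (4E,6E)-diene (alkenyl iodide plus alkenylzirconocene from a bis-furan 2-alkyne), then the iodoalkene back to an aldehyde (Takai).
- Key disconnection: the ring-oxygen–C5 bond of ring A and the bond from the exocyclic carbon to the stereocentre, leading to (2E)-3-methoxy-2-methylpent-2-en-4-ynoic acid and (E)-crotonaldehyde. Ring A is the only ring formed; furan rings B and C are bought.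
- The enynoic acid comes from ethyl propionate and 3-(trimethylsilyl)propiolic acid. The bis-furan alkyne comes from 3,4-dibromofuran, furan-3-carbaldehyde and pent-3-yn-1-ol.

Key step: step 5

Assumption: the sense of induction of the pyridine–oxazoline ligand in step 5 cannot be predicted with confidence. The (S)-tert-butyl ligand is written; its antipode is to be used if the opposite enal face is favoured.

**Route**

Step 1
Reactants: 1 3-(trimethylsilyl)propiolic acid
Product: 2 3-(trimethylsilyl)propynoyl chloride
Conditions: (COCl)2, DMF (cat.), CH2Cl2, 0 °C → rt; concentrate, use crude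
Reagents that add atoms: oxalyl chloride, ClC(=O)C(=O)Cl
Why: Standard acid chloride formation under Vilsmeier catalysis; the silyl group shields the alkyne terminus and the gaseous by-products leave on concentration.

Step 2
Reactants: 3 ethyl propionate; 2 3-(trimethylsilyl)propynoyl chloride
Product: 5 ethyl 2-methyl-3-oxo-5-(trimethylsilyl)pent-4-ynoate (racemic), via lithium enolate of ethyl propionate 4 (not isolated)
Conditions: LiN(i-Pr)2 (2.1 equiv), 3 (2.1 equiv), THF, −78 °C; then 2 (1.0 equiv), −78 °C; aq. NH4Cl
Reagents that add atoms: none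
Why: Crossed Claisen acylation of a preformed ester enolate by an acid chloride; the second equivalent of enolate deprotonates the more acidic β-keto ester as it forms, which should stop over-acylation, and the silyl group hinders conjugate addition to the ynone.

Step 3
Reactants: 5 ethyl 2-methyl-3-oxo-5-(trimethylsilyl)pent-4-ynoate
Product: 7 ethyl (2E)-3-methoxy-2-methyl-5-(trimethylsilyl)pent-2-en-4-ynoate, via potassium enolate 6 (not isolated)
Conditions: KOt-Bu (1.0 equiv), DMSO–THF, 0 °C → rt; then Me2SO4, rt
Reagents that add atoms: dimethyl sulfate, COS(=O)(=O)OC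
Why: O-alkylation of a dissociated potassium enolate by a hard electrophile in a dipolar aprotic solvent; the free enolate prefers the W-shaped form with its two oxygen atoms far apart, so methylation on oxygen should place methoxy trans to the ester and the alkyne cis to it, the (2E) geometry that lactonisation needs.

Step 4
Reactants: 7 ethyl (2E)-3-methoxy-2-methyl-5-(trimethylsilyl)pent-2-en-4-ynoate
Product: 8 (2E)-3-methoxy-2-methylpent-2-en-4-ynoic acid
Conditions: LiOH, THF–MeOH–H2O, rt; then 1 M HCl to pH 3, 0 °C
Reagents that add atoms: lithium hydroxide, [Li+].[OH-]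
Why: Saponification of the β-alkoxyacrylate ester with protodesilylation of the alkynylsilane in the same pot; the double-bond geometry is not touched and cold, brief acidification should spare the push–pull enol ether.

Step 5
Reactants: 8 (2E)-3-methoxy-2-methylpent-2-en-4-ynoic acid; 9 (E)-crotonaldehyde
Product: 12 (3S)-4-[(2E)-3-methoxy-4-methyl-5-oxofuran-2(5H)-ylidene]-3-methylbutanal, via alkenylpalladium bromide 10 (not isolated), via palladium enolate 11 (not isolated)
Conditions: Pd(OAc)2 (5 mol %), (S)-4-tert-butyl-2-(pyridin-2-yl)-4,5-dihydrooxazole (6 mol %), LiBr (10 mol %), 9 (5 equiv), AcOH, 25 °C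
Reagents that add atoms: none
Why: Proposed new method: divalent palladium carrying the pyridine–oxazoline ligand activates the terminal alkyne of 8 and the cis carboxyl group attacks the internal alkyne carbon anti to the metal, a 5-exo-dig closure of ring A that leaves palladium on the exocyclic CH carbon trans to the ring oxygen (10); syn insertion of crotonaldehyde into this alkenyl–palladium bond joins that carbon to the enal β-carbon (11), and protonolysis of the palladium enolate by AcOH, favoured over β-hydride elimination by bromide and the nitrogen chelate, releases aldehyde 12 and divalent palladium without a redox step. The closest known reaction type is the Pd(OAc)2–LiBr-catalysed nucleopalladation of alkynes, including anti-oxypalladative lactonisation of alkynoic acids, with insertion of acrolein or vinyl ketones and protonolysis, together with ligand-controlled enantioselective enone insertions in intramolecular acetoxypalladation cascades; the new element is the intermolecular, enantioselective use of a β-methyl enal. The new stereocentre is set in the insertion by the chiral ligand, which has to distinguish the two faces of the enal bound cis to the alkenyl group. The E geometry needs no further control, because carbon takes the place of palladium with retention after anti addition. The step needs 5-exo and not 6-endo attack, which the terminal alkyne and the fixed cis-enoate geometry should secure, and insertion faster than protonolysis of 10, which excess enal and a low bromide loading (one coordination site kept open, ligand kept on the metal) should favour.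

Step 6
Reactants: 12 (3S)-4-[(2E)-3-methoxy-4-methyl-5-oxofuran-2(5H)-ylidene]-3-methylbutanal
Product: 13 (5E)-5-[(2S,4E)-5-iodo-2-methylpent-4-en-1-ylidene]-4-methoxy-3-methylfuran-2(5H)-one
Conditions: CrCl2 (6 equiv), CHI3 (2 equiv), THF–1,4-dioxane, 0 °C → rt
Reagents that add atoms: iodoform, IC(I)I
Why: Takai iodo-olefination; the gem-dichromium species from CHI3 adds to the aldehyde and anti-elimination should give the (E)-iodoalkene, while divalent chromium leaves the lactone and the stereocentre β to the aldehyde alone.

Step 7
Reactants: 14 3,4-dibromofuran; 15 furan-3-carbaldehyde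
Product: 17 (4-bromofuran-3-yl)(furan-3-yl)methanol (racemic), via 4-bromofuran-3-yllithium 16 (not isolated)
Conditions: n-BuLi (1.0 equiv), Et2O, −78 °C; then 15, −78 °C; aq. NH4Cl
Reagents that add atoms: none
Why: Bromine–lithium exchange at one C–Br bond at −78 °C, cold enough to prevent migration of lithium to the α-position, followed by 1,2-addition to the aldehyde.

Step 8
Reactants: 17 (4-bromofuran-3-yl)(furan-3-yl)methanol
Product: 18 3-bromo-4-(furan-3-ylmethyl)furan
Conditions: Et3SiH, CF3CO2H, CH2Cl2, −40 → 0 °C
Reagents that add atoms: none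
Why: Ionic hydrogenation; the carbocation stabilised by two furan rings is trapped by hydride from the silane, which at low temperature should be faster than acid attack on the furans, and the C–Br bond is inert.

Step 9
Reactants: 19 pent-3-yn-1-ol
Product: 20 5-iodopent-2-yne
Conditions: I2, PPh3, imidazole, CH2Cl2, 0 °C → rt
Reagents that add atoms: iodine, II
Why: Appel-type iodination; iodide displaces the alkoxyphosphonium group of a primary alcohol by SN2.

Step 10
Reactants: 20 5-iodopent-2-yne; 18 3-bromo-4-(furan-3-ylmethyl)furan
Product: 22 3-(furan-3-ylmethyl)-4-(pent-3-yn-1-yl)furan, via pent-3-yn-1-ylzinc iodide 21 (not isolated)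
Conditions: Zn dust, LiCl, THF, 40 °C; then 18, Pd(OAc)2 (2 mol %), SPhos (4 mol %), THF, 50 °C
Reagents that add atoms: none
Why: Zinc insertion into the primary C–I bond gives a stable homopropargylic zinc reagent, and Negishi sp3–sp2 coupling at zerovalent palladium with a bulky biarylphosphine should join it to the bromofuran faster than β-hydride elimination.

Step 11
Reactants: 22 3-(furan-3-ylmethyl)-4-(pent-3-yn-1-yl)furan; 13 (5E)-5-[(2S,4E)-5-iodo-2-methylpent-4-en-1-ylidene]-4-methoxy-3-methylfuran-2(5H)-one
Product: 25 (5E)-5-[(2S,4E,6E)-9-[4-(furan-3-ylmethyl)furan-3-yl]-2,6-dimethylnona-4,6-dien-1-ylidene]-4-methoxy-3-methylfuran-2(5H)-one, via alkenylzirconocene chloride 23 (not isolated), via alkenylzinc chloride 24 (not isolated)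
Conditions: Cp2Zr(H)Cl (1.3 equiv per 22), THF, 50 °C; then ZnCl2, 0 °C; then 13, Pd(PPh3)4 (5 mol %), THF, rt
Reagents that add atoms: none
Why: Syn hydrozirconation of the 2-alkyne under equilibrating conditions (slight excess of hydride, warm) should place zirconium on the less hindered, methyl-bearing carbon with H and Zr cis; transmetalation to zinc and Negishi coupling at zerovalent palladium go with retention at both alkenyl carbons and need no base, so the (4E,6E)-diene forms with the stereocentre untouched.

Step 12
Reactants: 25 (5E)-5-[(2S,4E,6E)-9-[4-(furan-3-ylmethyl)furan-3-yl]-2,6-dimethylnona-4,6-dien-1-ylidene]-4-methoxy-3-methylfuran-2(5H)-one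
Product: 26 (5E)-5-[(2S,4E,6E)-9-[4-(furan-3-ylmethyl)furan-3-yl]-2,6-dimethylnona-4,6-dien-1-ylidene]-4-hydroxy-3-methylfuran-2(5H)-one (CNP0017516.1)
Conditions: LiCl, DMSO, 50 °C; then cold aq. HCl to pH 3
Reagents that add atoms: none
Why: SN2 demethylation of the vinylogous methyl ester by chloride, the tetronate being a good leaving group; the neutral conditions should spare the furans, the diene, the (E)-ylidene and the allylic stereocentre, and mild acidification frees the tetronic acid.

**Compound list**

1 | 3-(trimethylsilyl)propiolic acid | C[Si](C)(C)C#CC(=O)O | starting material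
2 | 3-(trimethylsilyl)propynoyl chloride | C[Si](C)(C)C#CC(Cl)=O | intermediate
3 | ethyl propionate | CCC(=O)OCC | starting material
4 | lithium enolate of ethyl propionate | CC=C(OCC)O[Li] | intermediate
5 | ethyl 2-methyl-3-oxo-5-(trimethylsilyl)pent-4-ynoate (racemic) | CCOC(=O)C(C)C(=O)C#C[Si](C)(C)C | intermediate
6 | potassium enolate of 5 | CCOC(=O)C(C)=C([O-])C#C[Si](C)(C)C.[K+] | intermediate
7 | ethyl (2E)-3-methoxy-2-methyl-5-(trimethylsilyl)pent-2-en-4-ynoate | CCOC(=O)/C(C)=C(/OC)C#C[Si](C)(C)C | intermediate
8 | (2E)-3-methoxy-2-methylpent-2-en-4-ynoic acid | C#C/C(OC)=C(/C)C(=O)O | intermediate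
9 | (E)-crotonaldehyde | C/C=C/C=O | starting material
10 | [(E)-(3-methoxy-4-methyl-5-oxofuran-2(5H)-ylidene)methyl]palladium bromide (chiral ligand omitted) | CC1=C(OC)/C(=C\[Pd]Br)OC1=O | intermediate
11 | C-bound palladium enolate of 12 (chiral ligand omitted) | CC1=C(OC)/C(=C\[C@@H](C)C([Pd]Br)C=O)OC1=O | intermediate
12 | (3S)-4-[(2E)-3-methoxy-4-methyl-5-oxofuran-2(5H)-ylidene]-3-methylbutanal | CC1=C(OC)/C(=C\[C@@H](C)CC=O)OC1=O | intermediate
13 | (5E)-5-[(2S,4E)-5-iodo-2-methylpent-4-en-1-ylidene]-4-methoxy-3-methylfuran-2(5H)-one | CC1=C(OC)/C(=C\[C@@H](C)C/C=C/I)OC1=O | intermediate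
14 | 3,4-dibromofuran | Brc1cocc1Br | starting material
15 | furan-3-carbaldehyde | O=Cc1ccoc1 | starting material
16 | 4-bromofuran-3-yllithium | [Li]c1cocc1Br | intermediate
17 | (4-bromofuran-3-yl)(furan-3-yl)methanol (racemic) | OC(c1cocc1Br)c1ccoc1 | intermediate
18 | 3-bromo-4-(furan-3-ylmethyl)furan | Brc1cocc1Cc1ccoc1 | intermediate
19 | pent-3-yn-1-ol | CC#CCCO | starting material
20 | 5-iodopent-2-yne | CC#CCCI | intermediate
21 | pent-3-yn-1-ylzinc iodide | CC#CCC[Zn]I | intermediate
22 | 3-(furan-3-ylmethyl)-4-(pent-3-yn-1-yl)furan | CC#CCCc1cocc1Cc1ccoc1 | intermediate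
23 | chlorobis(cyclopentadienyl)[(2E)-5-[4-(furan-3-ylmethyl)furan-3-yl]pent-2-en-2-yl]zirconium (cyclopentadienyl rings drawn σ-bonded) | C/C(=C\CCc1cocc1Cc1ccoc1)[Zr](Cl)(C1C=CC=C1)C1C=CC=C1 | intermediate
24 | [(2E)-5-[4-(furan-3-ylmethyl)furan-3-yl]pent-2-en-2-yl]zinc chloride | C/C(=C\CCc1cocc1Cc1ccoc1)[Zn]Cl | intermediate
25 | (5E)-5-[(2S,4E,6E)-9-[4-(furan-3-ylmethyl)furan-3-yl]-2,6-dimethylnona-4,6-dien-1-ylidene]-4-methoxy-3-methylfuran-2(5H)-one | CC1=C(OC)/C(=C\[C@@H](C)C/C=C/C(C)=C/CCc2cocc2Cc2ccoc2)OC1=O | intermediate
26 | (5E)-5-[(2S,4E,6E)-9-[4-(furan-3-ylmethyl)furan-3-yl]-2,6-dimethylnona-4,6-dien-1-ylidene]-4-hydroxy-3-methylfuran-2(5H)-one | CC1=C(O)/C(=C\[C@@H](C)C/C=C/C(C)=C/CCc2cocc2Cc2ccoc2)OC1=O | target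

**Step count**

Total: 12 steps. Longest linear sequence: 8 steps (steps 1, 2, 3, 4, 5, 6, 11, 12).

**Steps most likely to fail and fallbacks**

Step 5 (bears the label). Protonolysis of the alkenylpalladium species may outrun insertion of the sluggish β-substituted enal, giving only the 5-methylene lactone. The ligand may also discriminate the enal faces poorly, or bromide may displace it and open a racemic pathway. The fallback sets out from acid 8 and comes back at aldehyde 12, splitting the cascade into known reactions. Iodolactonisation of 8 (I2, NaHCO3, MeCN, 0 °C; anti addition, 5-exo) should give (5E)-5-(iodomethylidene)-4-methoxy-3-methylfuran-2(5H)-one F1, with iodine trans to the ring oxygen. Miyaura borylation (bis(pinacolato)diboron, PdCl2(PPh3)2, PPh3, KOPh, toluene, 50 °C) with retention should give (5E)-4-methoxy-3-methyl-5-[(4,4,5,5-tetramethyl-1,3,2-dioxaborolan-2-yl)methylidene]furan-2(5H)-one F2. Rhodium-catalysed asymmetric conjugate addition of F2 to crotonaldehyde 9 (Hayashi–Miyaura type; [RhCl(C2H4)2]2, chiral bicyclic diene ligand, KOH (cat.), dioxane–H2O) should then give 12. The alkene geometry is carried over with retention and the S centre comes from an established catalyst class.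

Step 11. Regiochemical equilibration of the hydrozirconation may stay incomplete for an unbranched 2-alkyne, leaving some zirconium on the carbon next to the CH2CH2 chain, and surplus hydride may attack the lactone of 13. The fallback sets out from bromide 18 and aldehyde 12 and comes back at 25; it fixes the methyl-bearing carbon by construction.
- Negishi coupling of 18 with (3-ethoxy-3-oxopropyl)zinc bromide (Pd(OAc)2, SPhos, THF) gives ethyl 3-[4-(furan-3-ylmethyl)furan-3-yl]propanoate F3.
- Reduction with i-Bu2AlH (CH2Cl2, −78 °C) gives 3-[4-(furan-3-ylmethyl)furan-3-yl]propanal F4.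
- Dibromo-olefination (CBr4, PPh3, CH2Cl2, 0 °C) gives 3-(4,4-dibromobut-3-en-1-yl)-4-(furan-3-ylmethyl)furan F5.
- Separately, the tin variant of the Takai olefination on 12 (CrCl2, Bu3SnCHBr2, LiI, DMF–THF) gives (5E)-4-methoxy-3-methyl-5-[(2S,4E)-2-methyl-5-(tributylstannyl)pent-4-en-1-ylidene]furan-2(5H)-one F6.
- Stille coupling of F5 with F6 (Pd2(dba)3, tri(2-furyl)phosphine, toluene) at the bromine trans to the chain gives (5E)-5-[(2S,4E,6Z)-6-bromo-9-[4-(furan-3-ylmethyl)furan-3-yl]-2-methylnona-4,6-dien-1-ylidene]-4-methoxy-3-methylfuran-2(5H)-one F7.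
- Negishi methylation of F7 with retention (MeZnCl, Pd(t-Bu3P)2, THF) gives 25.

Step 3. Methylation may go partly on carbon, or the enolate may react from a form that puts the alkyne trans to the ester; that isomer cannot lactonise in step 5. The fallback sets out from β-keto ester 5 and comes back at enol ether 7, replacing kinetic enolate alkylation by acid-catalysed, thermodynamically controlled enol ether formation. Trimethyl orthoformate with catalytic TsOH should give ethyl 3,3-dimethoxy-2-methyl-5-(trimethylsilyl)pent-4-ynoate F8. Warming F8 with catalytic TsOH while methanol is distilled off should give 7, since methoxy trans to the ester is the favoured arrangement of a β-alkoxyacrylate.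

**Further compounds**

F1 | step 5 | (5E)-5-(iodomethylidene)-4-methoxy-3-methylfuran-2(5H)-one | CC1=C(OC)/C(=C\I)OC1=O
F2 | step 5 | (5E)-4-methoxy-3-methyl-5-[(4,4,5,5-tetramethyl-1,3,2-dioxaborolan-2-yl)methylidene]furan-2(5H)-one | CC1=C(OC)/C(=C\B2OC(C)(C)C(C)(C)O2)OC1=O
F3 | step 11 | ethyl 3-[4-(furan-3-ylmethyl)furan-3-yl]propanoate | CCOC(=O)CCc1cocc1Cc1ccoc1
F4 | step 11 | 3-[4-(furan-3-ylmethyl)furan-3-yl]propanal | O=CCCc1cocc1Cc1ccoc1
F5 | step 11 | 3-(4,4-dibromobut-3-en-1-yl)-4-(furan-3-ylmethyl)furan | BrC(Br)=CCCc1cocc1Cc1ccoc1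
F6 | step 11 | (5E)-4-methoxy-3-methyl-5-[(2S,4E)-2-methyl-5-(tributylstannyl)pent-4-en-1-ylidene]furan-2(5H)-one | CC1=C(OC)/C(=C\[C@@H](C)C/C=C/[Sn](CCCC)(CCCC)CCCC)OC1=O
F7 | step 11 | (5E)-5-[(2S,4E,6Z)-6-bromo-9-[4-(furan-3-ylmethyl)furan-3-yl]-2-methylnona-4,6-dien-1-ylidene]-4-methoxy-3-methylfuran-2(5H)-one | CC1=C(OC)/C(=C\[C@@H](C)C/C=C/C(Br)=C/CCc2cocc2Cc2ccoc2)OC1=O
F8 | step 3 | ethyl 3,3-dimethoxy-2-methyl-5-(trimethylsilyl)pent-4-ynoate | CCOC(=O)C(C)C(OC)(OC)C#C[Si](C)(C)C
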